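**Strategy**

Everything rests on disconnecting the C2=C3 double bond of the styryl-bearing cyclopentenone (pentalene numbering; the C1 and C6 carbonyls flank the carbinol C6a). C2=C3 together with the C3–CH=CH–aryl arm is a 1-vinylcyclopentene, the fingerprint of ring-closing enyne metathesis. The precursor is a monocyclic 2,3-diarylcyclopentenone that carries, cis to one another, an ethynyl group on C4 and a cinnamoyl ketone on the carbinol carbon C5. In one operation a ruthenium carbene closes the second five-membered ring and moves the arylmethylidene end of the enone onto the alkyne terminus, so the (E)-styryl arm originates on the far side of the new ring.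

Key step: step 11

Remark: all seven phenols travel as benzyl ethers; in step 3 the antipode of the N-PINAP ligand is chosen in a pilot run so that adduct 6 is 3R, which maps onto C3a (S) of the target.

**Route**

Step 1
Reactants: 1 3,4,5-tris(benzyloxy)benzaldehyde
Product: 2 1,2,3-tris(benzyloxy)-5-ethynylbenzene
Conditions: dimethyl (1-diazo-2-oxopropyl)phosphonate, K2CO3, MeOH–THF, rt
Reagents that add atoms: dimethyl (1-diazo-2-oxopropyl)phosphonate, CC(=O)C(=[N+]=[N-])P(=O)(OC)OC
Why: Seyferth–Gilbert homologation with the Ohira–Bestmann reagent should turn the non-enolisable aryl aldehyde into the terminal alkyne under carbonate conditions that leave benzyl ethers untouched.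

Step 2
Reactants: 3 3-(triisopropylsilyl)prop-2-ynal; 4 Meldrum's acid (2,2-dimethyl-1,3-dioxane-4,6-dione)
Product: 5 2,2-dimethyl-5-[3-(triisopropylsilyl)prop-2-yn-1-ylidene]-1,3-dioxane-4,6-dione
Conditions: pyrrolidinium acetate (10 mol%), toluene, 4 Å MS, rt
Reagents that add atoms: none
Why: Knoevenagel condensation of the strongly acidic Meldrum's acid with the non-enolisable ynal should give the doubly activated acceptor, whose remote alkyne carbon is shielded by the bulky silyl group.

Step 3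
Reactants: 5 (1.5 equiv); 2
Product: 6 2,2-dimethyl-5-{(3R)-1-(triisopropylsilyl)-5-[3,4,5-tris(benzyloxy)phenyl]penta-1,4-diyn-3-yl}-1,3-dioxane-4,6-dione
Conditions: Cu(OAc)2·H2O (10 mol%), sodium L-ascorbate (20 mol%), N-PINAP ligand (single atropisomer, 10 mol%), H2O–t-BuOH, 0 °C
Reagents that add atoms: none
Why: Copper-catalysed asymmetric conjugate alkynylation of an alkylidene Meldrum's acid, in which the monovalent copper acetylide of 2 bound to the chiral P,N ligand adds 1,4 to the β-carbon and the ligand selects the face, setting the 3R centre (the future C3a).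

Step 4
Reactants: 6
Product: 8 methyl (3R)-3-[(triisopropylsilyl)ethynyl]-5-[3,4,5-tris(benzyloxy)phenyl]pent-4-ynoate, via malonic half ester 7 (not isolated)
Conditions: pyridine–MeOH (10:1), Cu powder (cat.), 100 °C
Reagents that add atoms: methanol, CO
Why: Alcoholysis of the Meldrum's acid ring with loss of acetone followed by decarboxylation of the malonic half ester should give the mono-ester, the weak base leaving the bis-propargylic stereocentre alone.

Step 5
Reactants: 8; 9 [3,5-bis(benzyloxy)phenyl]boronic acid (2 equiv)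
Product: 10 (4R)-3-[3,5-bis(benzyloxy)phenyl]-4-[(triisopropylsilyl)ethynyl]-2-[3,4,5-tris(benzyloxy)phenyl]cyclopent-2-en-1-one
Conditions: Ni(OAc)2·4H2O (10 mol%), 2-[2-(diphenylphosphino)ethyl]pyridine (10 mol%), 2,2,2-trifluoroethanol, 80 °C
Reagents that add atoms: none
Why: Nickel-catalysed anti-carbometallative arylative cyclisation, in which the aryl–nickel species (divalent nickel) adds across the aryl alkyne with the new aryl group on the alkyl-substituted carbon, the alkenylnickel isomerises E/Z and is acylated by the ester, so the two different aryl groups are placed regiospecifically on C3 and C2 while the stereocentre is a bystander.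

Step 6
Reactants: 11 3,5-bis(benzyloxy)benzaldehyde
Product: 13 (E)-3-[3,5-bis(benzyloxy)phenyl]prop-2-enoic acid, via arylidenemalonic acid 12 (not isolated)
Conditions: malonic acid, pyridine, piperidine (cat.), 100 °C
Reagents that add atoms: malonic acid, OC(=O)CC(O)=O
Why: Knoevenagel–Doebner condensation with decarboxylation should give the cinnamic acid as the thermodynamically preferred E isomer.

Step 7
Reactants: 13
Product: 14 (E)-3-[3,5-bis(benzyloxy)phenyl]prop-2-enoyl chloride
Conditions: (COCl)2, DMF (cat.), CH2Cl2, 0 °C → rt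
Reagents that add atoms: oxalyl chloride, ClC(=O)C(Cl)=O
Why: Acid chloride formation through the Vilsmeier-type chloroiminium catalyst proceeds under neutral conditions that preserve the E alkene and the benzyl ethers.

Step 8
Reactants: 10; 14
Product: 15 (4R)-5-{(E)-3-[3,5-bis(benzyloxy)phenyl]prop-2-enoyl}-3-[3,5-bis(benzyloxy)phenyl]-4-[(triisopropylsilyl)ethynyl]-2-[3,4,5-tris(benzyloxy)phenyl]cyclopent-2-en-1-one (C5 epimerisable, largely enol; used at once)
Conditions: LiN(SiMe3)2 (2.2 equiv), toluene–THF, −78 °C; then 14, −78 → 0 °C; aq. NH4Cl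
Reagents that add atoms: none
Why: Kinetic deprotonation should give the cross-conjugated lithium enolate at C5 rather than at the γ-position C4, and crossed Claisen C-acylation by the acid chloride gives the β-diketone, which the second equivalent of base stores as its enolate.

Step 9
Reactants: 15
Product: 16 (4R,5S)-5-{(E)-3-[3,5-bis(benzyloxy)phenyl]prop-2-enoyl}-3-[3,5-bis(benzyloxy)phenyl]-5-hydroxy-4-[(triisopropylsilyl)ethynyl]-2-[3,4,5-tris(benzyloxy)phenyl]cyclopent-2-en-1-one
Conditions: dimethyldioxirane (1.1 equiv, acetone solution), CH2Cl2, −40 → 0 °C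
Reagents that add atoms: dimethyldioxirane, CC1(C)OO1
Why: Electrophilic α-hydroxylation of the enolised β-diketone (epoxidation of the enol and ring opening) under substrate control, the dioxirane approaching C5 from the face opposite to the C4 alkynyl group so that OH ends trans to the alkyne and the cinnamoyl group cis to it.

Step 10
Reactants: 16
Product: 17 (4S,5S)-5-{(E)-3-[3,5-bis(benzyloxy)phenyl]prop-2-enoyl}-3-[3,5-bis(benzyloxy)phenyl]-4-ethynyl-5-hydroxy-2-[3,4,5-tris(benzyloxy)phenyl]cyclopent-2-en-1-one (the C4 descriptor changes by priority only)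
Conditions: Bu4NF, AcOH (1:1, 3 equiv), THF, 0 °C → rt
Reagents that add atoms: none
Why: Fluoride-induced protodesilylation of the alkynylsilane, buffered with acetic acid so that neither the γ-proton at C4 nor the base-sensitive α-hydroxy-β-diketone is attacked.

Step 11
Reactants: 17
Product: 18 (3aS,6aS)-3-{(E)-2-[3,5-bis(benzyloxy)phenyl]ethenyl}-4-[3,5-bis(benzyloxy)phenyl]-6a-hydroxy-5-[3,4,5-tris(benzyloxy)phenyl]-3a,6a-dihydropentalene-1,6-dione
Conditions: second-generation Hoveyda–Grubbs catalyst (5 mol%), toluene (0.005 M), 80 °C, argon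
Reagents that add atoms: none
Why: Ring-closing enyne metathesis of a 1,6-enyne: the propagating ruthenium arylidene [Ru]=CHAr adds to the terminal alkyne with ruthenium on the internal carbon, and the resulting vinylcarbene, which already carries the new CH=CHAr arm, undergoes ring-closing metathesis with the cinnamoyl C=C, forming the C2=C3 bond and releasing [Ru]=CHAr for the next turnover. The closest known reaction type is ruthenium-catalysed enyne ring-closing metathesis with alkylidene transfer from a 1,2-disubstituted alkene, including closures onto acrylate-type α,β-unsaturated carbonyl partners. The one ring that closes is the five-membered enone ring, formed in the exo mode (only the internal alkyne carbon enters the ring). No stereocentre is created: C4 and C5 of 17 become C3a and C6a unchanged, and because alkyne and enone are cis on the existing ring only the cis-fused bicyclo[3.3.0]octadienedione can form. The step needs exo over endo insertion and E geometry of the new arm: the terminal alkyne places ruthenium at the substituted carbon, the three-atom tether favours the five-membered ring, the conjugated aryl diene is most stable as E, and the tetrasubstituted diaryl enone of the first ring is inert to the carbene.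

Step 12
Reactants: 18
Product: 19 (3aS,6aS)-3-[(E)-2-(3,5-dihydroxyphenyl)ethenyl]-4-(3,5-dihydroxyphenyl)-6a-hydroxy-5-(3,4,5-trihydroxyphenyl)-3a,6a-dihydropentalene-1,6-dione (CNP0306657.1)
Conditions: BCl3 (excess), pentamethylbenzene (excess), CH2Cl2, −78 °C; CHCl3–MeOH quench at −78 °C
Reagents that add atoms: none
Why: Lewis acid-mediated debenzylation with pentamethylbenzene as a non-Lewis-basic cation scavenger should cleave all seven aryl benzyl ethers at low temperature without touching the alkenes, the tertiary carbinol or the electron-rich rings.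

**Compound list**

1 | 3,4,5-tris(benzyloxy)benzaldehyde | O=Cc1cc(OCc2ccccc2)c(OCc2ccccc2)c(OCc2ccccc2)c1 | starting material
2 | 1,2,3-tris(benzyloxy)-5-ethynylbenzene | C#Cc1cc(OCc2ccccc2)c(OCc2ccccc2)c(OCc2ccccc2)c1 | intermediate
3 | 3-(triisopropylsilyl)prop-2-ynal | O=CC#C[Si](C(C)C)(C(C)C)C(C)C | starting material
4 | Meldrum's acid (2,2-dimethyl-1,3-dioxane-4,6-dione) | CC1(C)OC(=O)CC(=O)O1 | starting material
5 | 2,2-dimethyl-5-[3-(triisopropylsilyl)prop-2-yn-1-ylidene]-1,3-dioxane-4,6-dione | CC1(C)OC(=O)C(=CC#C[Si](C(C)C)(C(C)C)C(C)C)C(=O)O1 | intermediate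
6 | 2,2-dimethyl-5-{(3R)-1-(triisopropylsilyl)-5-[3,4,5-tris(benzyloxy)phenyl]penta-1,4-diyn-3-yl}-1,3-dioxane-4,6-dione | CC1(C)OC(=O)C(C(=O)O1)[C@@H](C#C[Si](C(C)C)(C(C)C)C(C)C)C#Cc1cc(OCc2ccccc2)c(OCc2ccccc2)c(OCc2ccccc2)c1 | intermediate
7 | (3R)-2-(methoxycarbonyl)-3-[(triisopropylsilyl)ethynyl]-5-[3,4,5-tris(benzyloxy)phenyl]pent-4-ynoic acid (both C2 epimers; malonic half ester) | COC(=O)C(C(O)=O)[C@@H](C#C[Si](C(C)C)(C(C)C)C(C)C)C#Cc1cc(OCc2ccccc2)c(OCc2ccccc2)c(OCc2ccccc2)c1 | intermediate
8 | methyl (3R)-3-[(triisopropylsilyl)ethynyl]-5-[3,4,5-tris(benzyloxy)phenyl]pent-4-ynoate | COC(=O)C[C@@H](C#C[Si](C(C)C)(C(C)C)C(C)C)C#Cc1cc(OCc2ccccc2)c(OCc2ccccc2)c(OCc2ccccc2)c1 | intermediate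
9 | [3,5-bis(benzyloxy)phenyl]boronic acid | OB(O)c1cc(OCc2ccccc2)cc(OCc2ccccc2)c1 | starting material
10 | (4R)-3-[3,5-bis(benzyloxy)phenyl]-4-[(triisopropylsilyl)ethynyl]-2-[3,4,5-tris(benzyloxy)phenyl]cyclopent-2-en-1-one | CC(C)[Si](C#C[C@H]1C(c2cc(OCc3ccccc3)cc(OCc3ccccc3)c2)=C(c2cc(OCc3ccccc3)c(OCc3ccccc3)c(OCc3ccccc3)c2)C(=O)C1)(C(C)C)C(C)C | intermediate
11 | 3,5-bis(benzyloxy)benzaldehyde | O=Cc1cc(OCc2ccccc2)cc(OCc2ccccc2)c1 | starting material
12 | 2-{[3,5-bis(benzyloxy)phenyl]methylidene}propanedioic acid | OC(=O)C(=Cc1cc(OCc2ccccc2)cc(OCc2ccccc2)c1)C(O)=O | intermediate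
13 | (E)-3-[3,5-bis(benzyloxy)phenyl]prop-2-enoic acid | OC(=O)/C=C/c1cc(OCc2ccccc2)cc(OCc2ccccc2)c1 | intermediate
14 | (E)-3-[3,5-bis(benzyloxy)phenyl]prop-2-enoyl chloride | ClC(=O)/C=C/c1cc(OCc2ccccc2)cc(OCc2ccccc2)c1 | intermediate
15 | (4R)-5-{(E)-3-[3,5-bis(benzyloxy)phenyl]prop-2-enoyl}-3-[3,5-bis(benzyloxy)phenyl]-4-[(triisopropylsilyl)ethynyl]-2-[3,4,5-tris(benzyloxy)phenyl]cyclopent-2-en-1-one (C5 undefined, enolised) | CC(C)[Si](C#C[C@H]1C(c2cc(OCc3ccccc3)cc(OCc3ccccc3)c2)=C(c2cc(OCc3ccccc3)c(OCc3ccccc3)c(OCc3ccccc3)c2)C(=O)C1C(=O)/C=C/c1cc(OCc2ccccc2)cc(OCc2ccccc2)c1)(C(C)C)C(C)C | intermediate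
16 | (4R,5S)-5-{(E)-3-[3,5-bis(benzyloxy)phenyl]prop-2-enoyl}-3-[3,5-bis(benzyloxy)phenyl]-5-hydroxy-4-[(triisopropylsilyl)ethynyl]-2-[3,4,5-tris(benzyloxy)phenyl]cyclopent-2-en-1-one (alkynyl and acyl cis, OH trans to alkynyl) | CC(C)[Si](C#C[C@H]1C(c2cc(OCc3ccccc3)cc(OCc3ccccc3)c2)=C(c2cc(OCc3ccccc3)c(OCc3ccccc3)c(OCc3ccccc3)c2)C(=O)[C@@]1(O)C(=O)/C=C/c1cc(OCc2ccccc2)cc(OCc2ccccc2)c1)(C(C)C)C(C)C | intermediate
17 | (4S,5S)-5-{(E)-3-[3,5-bis(benzyloxy)phenyl]prop-2-enoyl}-3-[3,5-bis(benzyloxy)phenyl]-4-ethynyl-5-hydroxy-2-[3,4,5-tris(benzyloxy)phenyl]cyclopent-2-en-1-one (ethynyl and acyl cis) | C#C[C@H]1C(c2cc(OCc3ccccc3)cc(OCc3ccccc3)c2)=C(c2cc(OCc3ccccc3)c(OCc3ccccc3)c(OCc3ccccc3)c2)C(=O)[C@@]1(O)C(=O)/C=C/c1cc(OCc2ccccc2)cc(OCc2ccccc2)c1 | intermediate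
18 | (3aS,6aS)-3-{(E)-2-[3,5-bis(benzyloxy)phenyl]ethenyl}-4-[3,5-bis(benzyloxy)phenyl]-6a-hydroxy-5-[3,4,5-tris(benzyloxy)phenyl]-3a,6a-dihydropentalene-1,6-dione (cis-fused) | O=C1C=C(/C=C/c2cc(OCc3ccccc3)cc(OCc3ccccc3)c2)[C@H]2C(c3cc(OCc4ccccc4)cc(OCc4ccccc4)c3)=C(c3cc(OCc4ccccc4)c(OCc4ccccc4)c(OCc4ccccc4)c3)C(=O)[C@@]12O | intermediate
19 | (3aS,6aS)-3-[(E)-2-(3,5-dihydroxyphenyl)ethenyl]-4-(3,5-dihydroxyphenyl)-6a-hydroxy-5-(3,4,5-trihydroxyphenyl)-3a,6a-dihydropentalene-1,6-dione | O=C1C=C(/C=C/c2cc(O)cc(O)c2)[C@H]2C(c3cc(O)cc(O)c3)=C(c3cc(O)c(O)c(O)c3)C(=O)[C@@]12O | target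

**Step count and risks**

Total step count: 12. Longest linear sequence: 9 steps (step 1 or 2, then 3, 4, 5, 8, 9, 10, 11, 12).

Steps most likely to fail:

1. Step 11 (key step). Insertion of the terminal alkyne into the arylidene carbene may be slow next to the chelating carbonyl and hydroxyl groups. The cycle would then stall, the alkyne would oligomerise and part of the aryl-vinyl end would be drained as stilbene. Each ruthenium centre also transfers the benzylidene of the precatalyst once, which is why the loading is kept low. Fallback: ring closure and arm installation are separated. Setting out from 17, the same catalyst under ethylene (1 atm, toluene, 80 °C) should turn over through the more reactive methylidene carbene and give the vinyl bicycle (3aS,6aS)-4-[3,5-bis(benzyloxy)phenyl]-3-ethenyl-6a-hydroxy-5-[3,4,5-tris(benzyloxy)phenyl]-3a,6a-dihydropentalene-1,6-dione F1. The aryl-vinyl end leaves as 1,3-bis(benzyloxy)-5-ethenylbenzene F2, more of which is available from 11 by Wittig methylenation with Ph3P=CH2. After removal of ethylene, cross-metathesis of the terminal vinyl group of F1 with excess F2 (second-generation Hoveyda–Grubbs catalyst, CH2Cl2, 40 °C) should install the (E)-styryl arm and return to the route at 18.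

2. Step 5. Acylation of the alkenylnickel by a single, unactivated methyl ester may be slower than protodemetallation in the protic solvent, so that the open-chain hydroarylated alkene accumulates. Fallback: the electrophile is changed to the malonate diester, the substrate class on which this cyclisation is established. Setting out from 6, methanolysis (MeOH, reflux, through half ester 7) followed by TMSCHN2 should give dimethyl 2-{(3R)-1-(triisopropylsilyl)-5-[3,4,5-tris(benzyloxy)phenyl]penta-1,4-diyn-3-yl}propanedioate F3. The same nickel-catalysed arylative cyclisation with 9 should then give the β-keto ester methyl (5R)-4-[3,5-bis(benzyloxy)phenyl]-2-oxo-5-[(triisopropylsilyl)ethynyl]-3-[3,4,5-tris(benzyloxy)phenyl]cyclopent-3-ene-1-carboxylate F4. Krapcho dealkoxycarbonylation (LiCl, wet DMSO, 120 °C) returns to the route at 10.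

3. Step 3. The lipophilic solid alkyne may mix poorly with the aqueous phase, and the very electrophilic ynylidene acceptor may be hydrolysed or attacked at the remote alkyne carbon before the face-selective 1,4-addition, eroding conversion and enantiomeric purity. Fallback: the roles are inverted and the silylalkyne is added to an enal in organic solvent. Setting out from 2, formylation (n-BuLi, DMF, THF, −78 °C) should give 3-[3,4,5-tris(benzyloxy)phenyl]prop-2-ynal F5. Wittig olefination with Ph3P=CHCHO should give the enynal (E)-5-[3,4,5-tris(benzyloxy)phenyl]pent-2-en-4-ynal F6. Rhodium-catalysed asymmetric conjugate alkynylation with (triisopropylsilyl)acetylene ([Rh(OAc)(C2H4)2]2, DTBM-SEGPHOS, antipode chosen as in the remark) should give the aldehyde (3R)-3-[(triisopropylsilyl)ethynyl]-5-[3,4,5-tris(benzyloxy)phenyl]pent-4-ynal F7. Pinnick oxidation (NaClO2, NaH2PO4, 2-methyl-2-butene) should give (3R)-3-[(triisopropylsilyl)ethynyl]-5-[3,4,5-tris(benzyloxy)phenyl]pent-4-ynoic acid F8, and esterification with TMSCHN2 returns to the route at 8.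

**Further compounds**

F1 | step 11 | (3aS,6aS)-4-[3,5-bis(benzyloxy)phenyl]-3-ethenyl-6a-hydroxy-5-[3,4,5-tris(benzyloxy)phenyl]-3a,6a-dihydropentalene-1,6-dione | O=C1C=C(C=C)[C@H]2C(c3cc(OCc4ccccc4)cc(OCc4ccccc4)c3)=C(c3cc(OCc4ccccc4)c(OCc4ccccc4)c(OCc4ccccc4)c3)C(=O)[C@@]12O
F2 | step 11 | 1,3-bis(benzyloxy)-5-ethenylbenzene | C=Cc1cc(OCc2ccccc2)cc(OCc2ccccc2)c1
F3 | step 5 | dimethyl 2-{(3R)-1-(triisopropylsilyl)-5-[3,4,5-tris(benzyloxy)phenyl]penta-1,4-diyn-3-yl}propanedioate | COC(=O)C(C(=O)OC)[C@@H](C#C[Si](C(C)C)(C(C)C)C(C)C)C#Cc1cc(OCc2ccccc2)c(OCc2ccccc2)c(OCc2ccccc2)c1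
F4 | step 5 | methyl (5R)-4-[3,5-bis(benzyloxy)phenyl]-2-oxo-5-[(triisopropylsilyl)ethynyl]-3-[3,4,5-tris(benzyloxy)phenyl]cyclopent-3-ene-1-carboxylate (C1 epimers) | COC(=O)C1C(=O)C(c2cc(OCc3ccccc3)c(OCc3ccccc3)c(OCc3ccccc3)c2)=C(c2cc(OCc3ccccc3)cc(OCc3ccccc3)c2)[C@@H]1C#C[Si](C(C)C)(C(C)C)C(C)C
F5 | step 3 | 3-[3,4,5-tris(benzyloxy)phenyl]prop-2-ynal | O=CC#Cc1cc(OCc2ccccc2)c(OCc2ccccc2)c(OCc2ccccc2)c1
F6 | step 3 | (E)-5-[3,4,5-tris(benzyloxy)phenyl]pent-2-en-4-ynal | O=C/C=C/C#Cc1cc(OCc2ccccc2)c(OCc2ccccc2)c(OCc2ccccc2)c1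
F7 | step 3 | (3R)-3-[(triisopropylsilyl)ethynyl]-5-[3,4,5-tris(benzyloxy)phenyl]pent-4-ynal | O=CC[C@@H](C#C[Si](C(C)C)(C(C)C)C(C)C)C#Cc1cc(OCc2ccccc2)c(OCc2ccccc2)c(OCc2ccccc2)c1
F8 | step 3 | (3R)-3-[(triisopropylsilyl)ethynyl]-5-[3,4,5-tris(benzyloxy)phenyl]pent-4-ynoic acid | OC(=O)C[C@@H](C#C[Si](C(C)C)(C(C)C)C(C)C)C#Cc1cc(OCc2ccccc2)c(OCc2ccccc2)c(OCc2ccccc2)c1
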